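The route rests on cutting the C4–C4a bond of ring C as an intramolecular Friedel–Crafts acylation. In one operation an unmasked 2-aryl-3-aryloxypropanoic acid closes ring C at C4a, the only ring A carbon ortho to O1 and para to the free C7 hydroxyl, and leaves C4 as a ketone. That carbonyl makes C3–H acidic, so the racemic isoflavanone can afterwards be funnelled into the (3S) series by transfer hydrogenation with dynamic kinetic resolution, and the same C7 hydroxyl then expels the C4 oxygen through a para-quinone methide. The precursor is a protecting-group-free tert-butyl ester made by oxa-Michael addition of 2-methoxyresorcinol to a 2-arylacrylate.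

Key step: step 4

Remark: the stereocentre of the target is read from the SMILES as (3S); 1,2,3,4-tetramethoxybenzene, di-tert-butyl oxalate and 2-methoxyresorcinol are taken as catalogue compounds.

Step 1
Reactants: 1 1,2,3,4-tetramethoxybenzene; 2 di-tert-butyl oxalate
Product: 4 tert-butyl 2-oxo-2-(2,3,4,5-tetramethoxyphenyl)acetate, via aryllithium 3 (not isolated)
Conditions: n-BuLi, TMEDA, THF, 0 °C; then added to 2 (2.5 equiv), THF, −78 °C; AcOH quench
Reagents that add atoms: none
Why: Directed ortho-metalation places lithium at C5 next to the C4 methoxy group (C5 and C6 are equivalent), and inverse addition of aryllithium 3 to excess hindered oxalate should stop at mono-acylation because the tetrahedral adduct persists at −78 °C.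

Step 2
Reactants: 4 tert-butyl 2-oxo-2-(2,3,4,5-tetramethoxyphenyl)acetate
Product: 5 tert-butyl 2-(2,3,4,5-tetramethoxyphenyl)prop-2-enoate
Conditions: Ph3PCH3Br, KOtBu, THF, 0 °C to rt
Reagents that add atoms: methyltriphenylphosphonium bromide, C[P+](c1ccccc1)(c1ccccc1)c1ccccc1.[Br-]
Why: Wittig methylenation should take place only at the ketone carbonyl of the aryl glyoxylate, which is far more electrophilic than the tert-butyl ester.

Step 3
Reactants: 5 tert-butyl 2-(2,3,4,5-tetramethoxyphenyl)prop-2-enoate; 6 2-methoxybenzene-1,3-diol (2-methoxyresorcinol)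
Product: 7 tert-butyl 3-(3-hydroxy-2-methoxyphenoxy)-2-(2,3,4,5-tetramethoxyphenyl)propanoate (racemic)
Conditions: 6 (3 equiv), Cs2CO3 (0.2 equiv), MeCN, 40 °C
Reagents that add atoms: none
Why: In this base-catalysed oxa-Michael addition the phenoxide of symmetric diol 6 (either hydroxyl gives the same ether) adds to the terminal carbon of the 2-arylacrylate, excess 6 holds back a second addition, and C3 forms as a racemate, which is intended because it is made epimerisable in step 4 and set in step 5.

Step 4
Reactants: 7 tert-butyl 3-(3-hydroxy-2-methoxyphenoxy)-2-(2,3,4,5-tetramethoxyphenyl)propanoate (racemic)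
Product: 9 rac-7-hydroxy-8-methoxy-3-(2,3,4,5-tetramethoxyphenyl)-2,3-dihydro-4H-chromen-4-one, via carboxylic acid 8 (not isolated)
Conditions: TFA/CH2Cl2 (1:1), Et3SiH, rt; evaporate; P2O5/MeSO3H (Eaton's reagent), 45 °C
Reagents that add atoms: none
Why: TFA cleaves the tert-butyl ester by alkyl–oxygen ionisation (Et3SiH quenches the tert-butyl cation so that it cannot alkylate ring A or ring B), and in P2O5/MeSO3H acid 8 is activated as a mixed anhydride or acylium ion that C4a attacks with loss of a proton. The closest known reaction type is the intramolecular Friedel–Crafts acylation of 3-aryloxypropanoic acids to chroman-4-ones. Ring C closes in the 6-exo mode, the carbonyl oxygen staying outside the new six-membered ring (exo-trig at the mixed anhydride, exo-dig at the acylium ion). No stereocentre is controlled here: C3 enters racemic and the new C4 carbonyl deliberately makes it epimerisable for step 5. The regioselectivity is secured by the substrate, because C4a is the only hydrogen-bearing position ortho to O1 (the other is blocked by the C8 methoxy group), it is activated para by the free C7 hydroxyl, and the acyl carbon cannot reach ring B or any other ring A carbon through an unstrained ring.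

Step 5
Reactants: 9 rac-7-hydroxy-8-methoxy-3-(2,3,4,5-tetramethoxyphenyl)-2,3-dihydro-4H-chromen-4-one
Product: 12 (3S)-8-methoxy-3-(2,3,4,5-tetramethoxyphenyl)-3,4-dihydro-2H-chromen-7-ol, via cis-isoflavan-4-ol 10 (not isolated), via para-quinone methide 11 (not isolated)
Conditions: RuCl[(S,S)-TsDPEN](p-cymene) (3 mol %), HCO2H/Et3N (1:1), EtOAc, 45 °C
Reagents that add atoms: none
Why: In this asymmetric transfer hydrogenation of Noyori–Ikariya type with dynamic kinetic resolution, amine-mediated enolisation interconverts the enantiomers of 9 while the (S,S)-catalyst (sense chosen by analogy with chroman-4-one) should deliver hydride to C4 anti to the C3 aryl group of the (3S)-ketone to give cis-(3S,4S)-alcohol 10, whose benzylic hydroxyl is then expelled by the para C7 phenol and the resulting quinone methide 11 is reduced at C4 by the same ruthenium hydride, so C3 is set in the ketone reduction and not touched afterwards.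

Compound list
1 | 1,2,3,4-tetramethoxybenzene | COc1ccc(OC)c(OC)c1OC | starting material
2 | di-tert-butyl oxalate | CC(C)(C)OC(=O)C(=O)OC(C)(C)C | starting material
3 | 2,3,4,5-tetramethoxyphenyllithium | [Li]c1cc(OC)c(OC)c(OC)c1OC | intermediate
4 | tert-butyl 2-oxo-2-(2,3,4,5-tetramethoxyphenyl)acetate | CC(C)(C)OC(=O)C(=O)c1cc(OC)c(OC)c(OC)c1OC | intermediate
5 | tert-butyl 2-(2,3,4,5-tetramethoxyphenyl)prop-2-enoate | C=C(C(=O)OC(C)(C)C)c1cc(OC)c(OC)c(OC)c1OC | intermediate
6 | 2-methoxybenzene-1,3-diol (2-methoxyresorcinol) | COc1c(O)cccc1O | starting material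
7 | tert-butyl 3-(3-hydroxy-2-methoxyphenoxy)-2-(2,3,4,5-tetramethoxyphenyl)propanoate (racemic) | CC(C)(C)OC(=O)C(COc1cccc(O)c1OC)c1cc(OC)c(OC)c(OC)c1OC | intermediate
8 | 3-(3-hydroxy-2-methoxyphenoxy)-2-(2,3,4,5-tetramethoxyphenyl)propanoic acid (racemic) | OC(=O)C(COc1cccc(O)c1OC)c1cc(OC)c(OC)c(OC)c1OC | intermediate
9 | rac-7-hydroxy-8-methoxy-3-(2,3,4,5-tetramethoxyphenyl)-2,3-dihydro-4H-chromen-4-one | O=C1c2ccc(O)c(OC)c2OCC1c1cc(OC)c(OC)c(OC)c1OC | intermediate
10 | (3S,4S)-8-methoxy-3-(2,3,4,5-tetramethoxyphenyl)-3,4-dihydro-2H-chromene-4,7-diol (cis) | COc1cc([C@H]2COc3c(ccc(O)c3OC)[C@H]2O)c(OC)c(OC)c1OC | intermediate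
11 | (3S)-8-methoxy-3-(2,3,4,5-tetramethoxyphenyl)-2,3-dihydro-7H-chromen-7-one (para-quinone methide) | O=C1C=CC2=C[C@@H](c3cc(OC)c(OC)c(OC)c3OC)COC2=C1OC | intermediate
12 | (3S)-8-methoxy-3-(2,3,4,5-tetramethoxyphenyl)-3,4-dihydro-2H-chromen-7-ol | COc1cc([C@H]2COc3c(ccc(O)c3OC)C2)c(OC)c(OC)c1OC | target

Total step count: 5
Longest linear sequence: 5 steps (1 to 12)

Steps most likely to fail

Step 4 (key step). In the strongly acidic medium the activated acyl group may be intercepted by the 2'-methoxy oxygen of ring B (lactone formation with loss of methyl), or the β-aryloxy acid may fragment by retro-oxa-Michael before C4a attacks. The fallback closes ring C at the same bond before ring B is attached and then brings in ring B by enolate arylation. It sets out from 6. Conjugate addition of excess 6 to acrylonitrile (cat. benzyltrimethylammonium hydroxide) should give 3-(3-hydroxy-2-methoxyphenoxy)propanenitrile F1. Intramolecular Houben–Hoesch acylation (CF3SO3H/TFA, then water) should give 7-hydroxy-8-methoxy-2,3-dihydro-4H-chromen-4-one F2. Benzylation (BnBr, K2CO3, acetone) should give 7-(benzyloxy)-8-methoxy-2,3-dihydro-4H-chromen-4-one F3. Palladium-catalysed α-arylation (Pd2(dba)3, XPhos, NaOtBu, toluene, 80 °C) with 1-bromo-2,3,4,5-tetramethoxybenzene F4 (from 1 with NBS in MeCN) should give rac-7-(benzyloxy)-8-methoxy-3-(2,3,4,5-tetramethoxyphenyl)-2,3-dihydro-4H-chromen-4-one F5. Hydrogenolysis of the benzyl ether (H2, Pd/C, EtOAc) comes back to the route at 9.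

Step 3. The reversible conjugate addition may stall on the hindered acrylate, a second addition may occur at the remaining hydroxyl, or the resorcinol-type ring may be C-alkylated through its dianion. The fallback differentiates the two hydroxyls first, so that one fully deprotonated phenoxide can be driven with excess acceptor. It sets out from 6. Monobenzylation (BnBr, 1 equiv, K2CO3, acetone) should give 3-(benzyloxy)-2-methoxyphenol F6. Addition of its potassium salt to excess 5 (KOtBu, THF, 0 °C) should give rac-tert-butyl 3-[3-(benzyloxy)-2-methoxyphenoxy]-2-(2,3,4,5-tetramethoxyphenyl)propanoate F7. Hydrogenolysis (H2, Pd/C, EtOAc) comes back to the route at 7.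

Step 5. The deoxygenation stage may lag behind the ketone reduction, or the quinone methide may tautomerise towards the isoflav-3-ene and erode the C3 configuration. The fallback separates the two events and removes the C4 oxygen without a quinone methide. It sets out from 9: the transfer hydrogenation is run at 25 °C and stopped at cis-alcohol 10, which is isolated. Hydrogenolysis of its benzylic C4–O bond (H2, Pd/C, EtOH with a little AcOH) then comes back to the route at 12. No new compound is made.

Further compounds
F1 | step 4 | 3-(3-hydroxy-2-methoxyphenoxy)propanenitrile | N#CCCOc1cccc(O)c1OC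
F2 | step 4 | 7-hydroxy-8-methoxy-2,3-dihydro-4H-chromen-4-one | O=C1CCOc2c1ccc(O)c2OC
F3 | step 4 | 7-(benzyloxy)-8-methoxy-2,3-dihydro-4H-chromen-4-one | O=C1CCOc2c1ccc(OCc3ccccc3)c2OC
F4 | step 4 | 1-bromo-2,3,4,5-tetramethoxybenzene | COc1cc(Br)c(OC)c(OC)c1OC
F5 | step 4 | rac-7-(benzyloxy)-8-methoxy-3-(2,3,4,5-tetramethoxyphenyl)-2,3-dihydro-4H-chromen-4-one | O=C1c2ccc(OCc3ccccc3)c(OC)c2OCC1c1cc(OC)c(OC)c(OC)c1OC
F6 | step 3 | 3-(benzyloxy)-2-methoxyphenol | COc1c(O)cccc1OCc1ccccc1
F7 | step 3 | rac-tert-butyl 3-[3-(benzyloxy)-2-methoxyphenoxy]-2-(2,3,4,5-tetramethoxyphenyl)propanoate | CC(C)(C)OC(=O)C(COc1cccc(OCc2ccccc2)c1OC)c1cc(OC)c(OC)c(OC)c1OC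
F0 | step 5 | none | none
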